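Electrophile left over at the end of this flask was what I set out to reckon, together with the free share of the nucleophile.

solid electrophile 28 mM; free base 22.4 mM; protonated nucleophile 36.4 mM; protic impurity 28.0 mM; time 2.5 min

    nucleophile + acid set free ⇌ protonated nucleophile, settled at all times (K1 = 1.2 × 10⁵ M⁻¹)
    solid electrophile ⇌ electrophile, rate k2*(cs2 - [electrophile]) while solid is left; crystals form when [electrophile] > cs2 (cs2 = 27 mM, k2 = 0.11 s⁻¹)
    acid set free → by-product carried off (k3 = 0.0072 s⁻¹)
    electrophile + protic impurity → quenched substrate (k4 = 0.55 M⁻¹ s⁻¹)
    acid set free + free base ⇌ salt of the base, settled at all times (K5 = 1.0 × 10⁵ M⁻¹)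
    electrophile + nucleophile → acid set free + target (k6 = 2.7 M⁻¹ s⁻¹)

- solid, in amounts per volume of the solution: solid electrophile
- at the start none of the solid electrophile is in solution
- what has only dissolved of solid electrophile counts as not reacted
- run time (flask): 2.5 min

* part of the solid electrophile that has reacted (what has only dissolved counts as not reacted) at 2.5 min
* share of the unused nucleophile that is free and not bound as protonated nucleophile, at 2.5 min

1. First instants. The solid entered solution with a time constant of 9.09 s, much shorter than the run. The nucleophile was charged bound, and free base released it, with an exchange constant of 0.833. At equal concentrations, the electrophile favoured nucleophile over protic impurity by a selectivity factor of 4.91.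

2. Middle. Each target cost two basic sites: one nucleophile consumed and one acid set free to be bound. Free base was the spare capacity, so I kept 11.2 mM as the target ceiling, half the free base charged, counting no acid carried off and none unbound; that was 40.0 % of the solid charged. Free base, rather than electrophile, was thus the limiting reagent for target, with a ceiling lower than the charge.

3. Crossing. Past the ceiling, I let protic impurity take the electrophile. Placing the crossing at time zero left 16.8 mM of electrophile against 28.0 mM of impurity, a gap of 11.2 mM. In second-order reckoning, their ratio grew to 4.20 by the end. My reckoning thus left 3.50 mM of electrophile and gave 87.5 % reacted.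

4. End. At the ceiling, I counted 25.2 mM of protonated nucleophile and the whole free base charge of 22.4 mM as salt, and reckoned 0.659 mM of acid unbound. My free share was 1.25 %.

The forecast said 95.5 % and 14 %, holding that “The nucleophile's free share is set by proton sharing with the base”. My figures were lower on both counts.

The flask gave 88.4 % and 1.99 %; from 1.25 min to 2.50 min, quenched substrate gained 11 percentage points, more than the 2.4 points gained by target, which ended at 39.3 % against a ceiling of 40.0 %. In the neighbour flask with 48 mM of solid electrophile, the same ceiling is 23.3 % of the charge and the same count, from 36.8 mM and a gap of −8.80 mM, leaves 13.9 mM, or 29.0 %, as electrophile; that flask ended with target at 25.0 % and electrophile at 29.4 %.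

The constants belong to no real substance; the flask was simulated.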